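The route rests on cutting the pyran ring at C2, so that both the C2–aryl bond and the O1–C2 bond are made last. C2 is benzylic to ring B (the 2,4,6-trihydroxy-3,5-diformylphenyl ring) and bonded to O1, and ring B's precursor has a single unsubstituted carbon; C2 can therefore be an aldehyde carbon whose configuration equilibrates through a ring B o-quinone methide. In one operation the key step joins complete ring B to C2 and recloses the pyran 2,3-trans. Its precursor is an enantioenriched chroman-2-ol on benzyl-capped isovalerylphloroglucinol (ring A), whose C3 isopropyl stereocentre is set by enamine catalysis.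

Key step: step 10

Remark on the chemistry: the (S)-configured catalyst in step 8 is assigned by the usual shielding model for diarylprolinol silyl ether enamines (electrophile enters anti to the CPh2OSiMe3 arm); because isopropyl outranks the new CH2–aryl group at C3, that sense of attack corresponds to 3S.

Step 1
Reactants: 1 phloroglucinol; 2 isovaleryl chloride (3-methylbutanoyl chloride)
Product: 3 3-methyl-1-(2,4,6-trihydroxyphenyl)butan-1-one (isovalerylphloroglucinol)
Conditions: AlCl3 (3.5 equiv), CH2Cl2/MeNO2, 0 °C to rt; then ice/aq. HCl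
Reagents that add atoms: none
Why: Friedel–Crafts C-acylation of the symmetrical, strongly activated triphenol; the first acyl group, chelated to aluminium, deactivates the ring so that monoacylation should stop cleanly.

Step 2
Reactants: 3 isovalerylphloroglucinol
Product: 4 1-[2,6-dihydroxy-4-(methoxymethoxy)phenyl]-3-methylbutan-1-one
Conditions: MOMCl (1.05 equiv), iPr2NEt, CH2Cl2, 0 °C
Reagents that add atoms: chloromethyl methyl ether, COCCl
Why: Selective Williamson-type O-alkylation: the OH para to the ketone is the most acidic and is not hydrogen-bonded to the carbonyl, unlike the two ortho OH groups, so one equivalent of electrophile with a weak amine base should go there.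

Step 3
Reactants: 4 para-MOM ether
Product: 5 1-[2,6-bis(benzyloxy)-4-(methoxymethoxy)phenyl]-3-methylbutan-1-one
Conditions: BnBr (2.6 equiv), K2CO3, cat. Bu4NI, DMF, 60 °C
Reagents that add atoms: benzyl bromide, BrCc1ccccc1
Why: Williamson ether synthesis on both chelated phenols; the acetal on the para oxygen is inert to carbonate in warm DMF, where a phenolic silyl ether para to a ketone would be at risk of cleavage and over-benzylation.

Step 4
Reactants: 5 bis(benzyl) MOM ether
Product: 6 1-[2,6-bis(benzyloxy)-4-hydroxyphenyl]-3-methylbutan-1-one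
Conditions: HCl (cat.), MeOH/THF, 40 °C
Reagents that add atoms: none
Why: Acid-catalysed acetal solvolysis frees the single phenol para to the ketone; benzyl ethers and the ketone are stable to dilute methanolic HCl.

Step 5
Reactants: 6 para-phenol; 7 formaldehyde (used as paraformaldehyde)
Product: 8 2,4-bis(benzyloxy)-6-hydroxy-3-(3-methylbutanoyl)benzaldehyde
Conditions: MgCl2 (anhydrous), Et3N, (CH2O)n, MeCN, reflux; aq. HCl work-up
Reagents that add atoms: none
Why: Magnesium-mediated ortho-formylation (Casnati–Skattebøl): formaldehyde is delivered within the Mg phenoxide only ortho to the free OH, a second formaldehyde serves as hydride acceptor, and the chelated formyl group deactivates the ring so that the equivalent second ortho position should stay untouched.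

Step 6
Reactants: 8 salicylaldehyde
Product: 9 1-[2,6-bis(benzyloxy)-4-hydroxy-3-(hydroxymethyl)phenyl]-3-methylbutan-1-one
Conditions: NaBH4 (1 equiv), THF/MeOH, −10 to 0 °C; pH 7 buffer work-up; used crude
Reagents that add atoms: none
Why: Chemoselective borohydride reduction: the aldehyde reacts well before the ketone, which is screened by two ortho benzyloxy groups, and the cold neutral work-up avoids ionising the electron-rich salicyl alcohol.

Step 7
Reactants: 9 salicyl alcohol
Product: 10 1-{2,6-bis(benzyloxy)-4-hydroxy-3-[(4-methylbenzenesulfonyl)methyl]phenyl}-3-methylbutan-1-one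
Conditions: p-TolSO2H (1.5 equiv), CH2Cl2, rt
Reagents that add atoms: p-toluenesulfinic acid, Cc1ccc(cc1)S(=O)O
Why: Acid-promoted SN1-type substitution of the benzylic hydroxyl: the sulfinic acid ionises the highly stabilised benzylic position and sulfinate is captured at sulfur, giving a stable sulfone that releases the quinone methide only under base.

Step 8
Reactants: 10 ortho-tosylmethyl phenol; 11 isovaleraldehyde (3-methylbutanal)
Product: 14 1-[(3S)-5,7-bis(benzyloxy)-2-hydroxy-3-(propan-2-yl)-3,4-dihydro-2H-chromen-6-yl]-3-methylbutan-1-one (lactol; both anomers), via ring A o-quinone methide 12 (not isolated), via open-chain hydroxy aldehyde 13 (not isolated)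
Conditions: (S)-α,α-diphenylprolinol trimethylsilyl ether (20 mol %), 11 (3 equiv), NaHCO3 (2 equiv), CH2Cl2/H2O, 0 °C to rt
Reagents that add atoms: none
Why: Enamine-catalysed formal oxa-[4+2] (Michael addition then hemiacetalisation): base expels sulfinate from the phenoxide of 10 to give 12, the catalyst-bound E-enamine of 11 adds through the face remote from the CPh2OSiMe3 arm to form C4–C3 and set C3 as S, and the released 13 closes to the lactol, which protects the α-stereocentre; the anomeric carbon is left unassigned because it is consumed in step 10.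

Step 9
Reactants: 1 phloroglucinol
Product: 15 2,4,6-trihydroxybenzene-1,3-dicarbaldehyde (2,4-diformylphloroglucinol)
Conditions: POCl3 (2.3 equiv), DMF, 1,4-dioxane, 0 °C to rt; then H2O
Reagents that add atoms: N,N-dimethylformamide, CN(C)C=O (both formyl carbons); water, O (formyl oxygens, on aqueous work-up)
Why: Vilsmeier–Haack formylation: the chloroiminium electrophile substitutes the triphenol twice, the doubly substituted ring is too deactivated for a third attack, and aqueous work-up unmasks the dialdehyde with exactly one ring CH left.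

Step 10
Reactants: 14 (3S)-lactol; 15 2,4-diformylphloroglucinol
Product: 18 5-[(2R,3S)-5,7-bis(benzyloxy)-6-(3-methylbutanoyl)-3-(propan-2-yl)-3,4-dihydro-2H-chromen-2-yl]-2,4,6-trihydroxybenzene-1,3-dicarbaldehyde (5,7-di-O-benzyl ether of the target), via ring B carbinol adduct 16 (not isolated), via ring B o-quinone methide 17 (not isolated)
Conditions: 15 (1.2 equiv), NaOAc, AcOH/THF, 45 °C, held until the C2 epimers have converged
Reagents that add atoms: none
Why: Proposed new method: in the acetate buffer lactol 14 reacts as a masked aldehyde through its ring-chain tautomer (the open hydroxy aldehyde form already met in step 8), whose carbonyl carbon is attacked by the single unsubstituted carbon of 15 (reacting as its vinylogous enolate) to give the benzylic carbinol 16; loss of water from 16 gives ring B o-quinone methide 17, which the C8a phenol of ring A captures to form the O1–C2 bond. The closest known reactions are the Knoevenagel-type condensation of 2,4-diformylphloroglucinol with aliphatic aldehydes to o-quinone methides (trapped so far by alkenes in hetero-Diels–Alder reactions) and the acid-mediated C-arylation of lactols by phloroglucinols (aryl C-glycosylation); intramolecular phenol capture on a chroman-2-ol is the untested part. The pyran ring closes by a 6-exo-trig oxa-Michael addition. C2 is set under thermodynamic control: the oxa-Michael step is reversible through 17, so both C2 epimers should drain into the 2,3-trans chroman with aryl and isopropyl both equatorial, which is 2R given the 3S centre already in place. The step needs C- over O-attack (15 has one nucleophilic carbon and O-aryl acetals revert), closure on the oxygen para to the ketone (both ortho oxygens are benzylated) and retention at C3 (the lactol keeps the free aldehyde concentration low, no amine is present, and intramolecular capture of 17 should outrun its tautomerisation to the styrene).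

Step 11
Reactants: 18 di-O-benzyl ether
Product: 19 5-[(2R,3S)-5,7-dihydroxy-6-(3-methylbutanoyl)-3-(propan-2-yl)-3,4-dihydro-2H-chromen-2-yl]-2,4,6-trihydroxybenzene-1,3-dicarbaldehyde (CNP0551232.1)
Conditions: BCl3 (1 M in CH2Cl2, excess), pentamethylbenzene, CH2Cl2, −78 °C; MeOH quench at −78 °C, then aqueous work-up
Reagents that add atoms: none
Why: Chelation-assisted Lewis-acid ether cleavage: BCl3 bound to the ketone carbonyl reaches both flanking benzyl ethers, pentamethylbenzene removes the benzyl cations by Friedel–Crafts capture before they can alkylate the electron-rich rings, and at −78 °C the formyl groups, the C2–O1 bond and both stereocentres should be left alone.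

Compound list
1 | phloroglucinol (benzene-1,3,5-triol) | Oc1cc(O)cc(O)c1 | starting material
2 | isovaleryl chloride (3-methylbutanoyl chloride) | CC(C)CC(Cl)=O | starting material
3 | 3-methyl-1-(2,4,6-trihydroxyphenyl)butan-1-one | CC(C)CC(=O)c1c(O)cc(O)cc1O | intermediate
4 | 1-[2,6-dihydroxy-4-(methoxymethoxy)phenyl]-3-methylbutan-1-one | CC(C)CC(=O)c1c(O)cc(OCOC)cc1O | intermediate
5 | 1-[2,6-bis(benzyloxy)-4-(methoxymethoxy)phenyl]-3-methylbutan-1-one | CC(C)CC(=O)c1c(OCc2ccccc2)cc(OCOC)cc1OCc1ccccc1 | intermediate
6 | 1-[2,6-bis(benzyloxy)-4-hydroxyphenyl]-3-methylbutan-1-one | CC(C)CC(=O)c1c(OCc2ccccc2)cc(O)cc1OCc1ccccc1 | intermediate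
7 | formaldehyde (used as paraformaldehyde) | C=O | starting material
8 | 2,4-bis(benzyloxy)-6-hydroxy-3-(3-methylbutanoyl)benzaldehyde | CC(C)CC(=O)c1c(OCc2ccccc2)cc(O)c(C=O)c1OCc1ccccc1 | intermediate
9 | 1-[2,6-bis(benzyloxy)-4-hydroxy-3-(hydroxymethyl)phenyl]-3-methylbutan-1-one | CC(C)CC(=O)c1c(OCc2ccccc2)cc(O)c(CO)c1OCc1ccccc1 | intermediate
10 | 1-{2,6-bis(benzyloxy)-4-hydroxy-3-[(4-methylbenzenesulfonyl)methyl]phenyl}-3-methylbutan-1-one | CC(C)CC(=O)c1c(OCc2ccccc2)cc(O)c(CS(=O)(=O)c2ccc(C)cc2)c1OCc1ccccc1 | intermediate
11 | isovaleraldehyde (3-methylbutanal) | CC(C)CC=O | starting material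
12 | 3,5-bis(benzyloxy)-6-methylidene-4-(3-methylbutanoyl)cyclohexa-2,4-dien-1-one (ring A o-quinone methide) | CC(C)CC(=O)C1=C(OCc2ccccc2)C(=C)C(=O)C=C1OCc1ccccc1 | intermediate
13 | (2S)-2-{[2,4-bis(benzyloxy)-6-hydroxy-3-(3-methylbutanoyl)phenyl]methyl}-3-methylbutanal | CC(C)CC(=O)c1c(OCc2ccccc2)cc(O)c(C[C@@H](C(C)C)C=O)c1OCc1ccccc1 | intermediate
14 | 1-[(3S)-5,7-bis(benzyloxy)-2-hydroxy-3-(propan-2-yl)-3,4-dihydro-2H-chromen-6-yl]-3-methylbutan-1-one (lactol, both anomers) | CC(C)CC(=O)c1c(OCc3ccccc3)cc2c(c1OCc1ccccc1)C[C@@H](C(C)C)C(O)O2 | intermediate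
15 | 2,4,6-trihydroxybenzene-1,3-dicarbaldehyde (2,4-diformylphloroglucinol) | O=Cc1c(O)cc(O)c(C=O)c1O | intermediate
16 | 5-{(2S)-2-{[2,4-bis(benzyloxy)-6-hydroxy-3-(3-methylbutanoyl)phenyl]methyl}-1-hydroxy-3-methylbutyl}-2,4,6-trihydroxybenzene-1,3-dicarbaldehyde (ring B carbinol adduct, both carbinol epimers) | CC(C)CC(=O)c1c(OCc2ccccc2)cc(O)c(C[C@@H](C(C)C)C(O)c2c(O)c(C=O)c(O)c(C=O)c2O)c1OCc1ccccc1 | intermediate
17 | 5-{(2S)-2-[[2,4-bis(benzyloxy)-6-hydroxy-3-(3-methylbutanoyl)phenyl]methyl]-3-methylbutylidene}-2,4-dihydroxy-6-oxocyclohexa-1,3-diene-1,3-dicarbaldehyde (ring B o-quinone methide, alkene geometry open) | CC(C)CC(=O)c1c(OCc2ccccc2)cc(O)c(C[C@@H](C(C)C)C=C2C(=O)C(C=O)=C(O)C(C=O)=C2O)c1OCc1ccccc1 | intermediate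
18 | 5-[(2R,3S)-5,7-bis(benzyloxy)-6-(3-methylbutanoyl)-3-(propan-2-yl)-3,4-dihydro-2H-chromen-2-yl]-2,4,6-trihydroxybenzene-1,3-dicarbaldehyde | CC(C)CC(=O)c1c(OCc3ccccc3)cc2c(c1OCc1ccccc1)C[C@@H](C(C)C)[C@H](c1c(O)c(C=O)c(O)c(C=O)c1O)O2 | intermediate
19 | 5-[(2R,3S)-5,7-dihydroxy-6-(3-methylbutanoyl)-3-(propan-2-yl)-3,4-dihydro-2H-chromen-2-yl]-2,4,6-trihydroxybenzene-1,3-dicarbaldehyde (CNP0551232.1) | CC(C)CC(=O)c1c(O)cc2c(c1O)C[C@@H](C(C)C)[C@H](c1c(O)c(C=O)c(O)c(C=O)c1O)O2 | target

Total step count: 11.
Longest linear sequence: 10 steps (steps 1 to 8, then 10 and 11, from phloroglucinol); step 9 is a one-step branch.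

Steps most likely to fail

1. Step 10 (Proposed new method). The C3 configuration may erode, either by enolisation of the open aldehyde form or by tautomerisation of the ring B quinone methide to the styrene before the ring closes. The C–C bond may also form slowly, because the nucleophile carries two formyl groups. The fallback uses known chemistry, sets out from 14 and returns at 18. Lactol 14 is C-arylated at the lactol carbon with excess phloroglucinol 1 under Lewis acid (BF3·OEt2, MeCN/CH2Cl2, −30 °C), as in the aryl C-glycosylation of phloroglucinols. The arene should enter anti to the C3 isopropyl group and give 1-[(2R,3S)-5,7-bis(benzyloxy)-3-(propan-2-yl)-2-(2,4,6-trihydroxyphenyl)-3,4-dihydro-2H-chromen-6-yl]-3-methylbutan-1-one F1. Vilsmeier–Haack double formylation (POCl3, DMF, EtOAc, 0 °C to rt; H2O) then fills the two free positions of ring B to give 18. Ring A is an acylated triether without a free phenol, so it should lag well behind the free triphenol ring.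

2. Step 8. The unsubstituted quinone methide may self-condense faster than the hindered enamine captures it. Facial selectivity may be insufficient, or enantiopurity may erode through re-enamination of the product. The fallback sets out from 10 and 11 and returns at 14. Aldehyde 11 is condensed with morpholine (K2CO3, 0 °C) to the preformed enamine 4-[(1E)-3-methylbut-1-en-1-yl]morpholine F2. Used in excess with 10 and K2CO3 in MeCN at rt, it traps the quinone methide in a Stork-enamine hetero-Diels–Alder addition. This gives the racemic 2-morpholinochroman 1-[5,7-bis(benzyloxy)-2-(morpholin-4-yl)-3-(propan-2-yl)-3,4-dihydro-2H-chromen-6-yl]-3-methylbutan-1-one F3. Mild hydrolysis (aq. AcOH, THF, rt) gives the racemic lactol F4. Preparative chromatography on a chiral stationary phase delivers 14, and the (3R)-lactol F5 is set aside.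

3. Step 11. The Lewis acid may ionise the C2–O1 bond, since the C2 cation is stabilised by ring B. That would lead to epimerisation, capture by the scavenger, or reclosure on a newly freed ortho oxygen; cleavage of the second benzyl ether may also be incomplete. The fallback sets out from 18 and returns at 19. It replaces acidolysis by reductive unmasking: catalytic hydrogenolysis (H2 at 1 atm, Pd/C, EtOAc, rt), stopped after uptake of two equivalents. No cation is generated at C2. The strongly chelated formyl groups should reduce more slowly than the O-benzyl bonds cleave. This fallback creates no new compound (F0).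

Further compounds
F1 | step 10 | 1-[(2R,3S)-5,7-bis(benzyloxy)-3-(propan-2-yl)-2-(2,4,6-trihydroxyphenyl)-3,4-dihydro-2H-chromen-6-yl]-3-methylbutan-1-one | CC(C)CC(=O)c1c(OCc3ccccc3)cc2c(c1OCc1ccccc1)C[C@@H](C(C)C)[C@H](c1c(O)cc(O)cc1O)O2
F2 | step 8 | 4-[(1E)-3-methylbut-1-en-1-yl]morpholine | CC(C)/C=C/N1CCOCC1
F3 | step 8 | racemic 1-[5,7-bis(benzyloxy)-2-(morpholin-4-yl)-3-(propan-2-yl)-3,4-dihydro-2H-chromen-6-yl]-3-methylbutan-1-one | CC(C)CC(=O)c1c(OCc3ccccc3)cc2c(c1OCc1ccccc1)CC(C(C)C)C(N1CCOCC1)O2
F4 | step 8 | racemic 1-[5,7-bis(benzyloxy)-2-hydroxy-3-(propan-2-yl)-3,4-dihydro-2H-chromen-6-yl]-3-methylbutan-1-one | CC(C)CC(=O)c1c(OCc3ccccc3)cc2c(c1OCc1ccccc1)CC(C(C)C)C(O)O2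
F5 | step 8 | 1-[(3R)-5,7-bis(benzyloxy)-2-hydroxy-3-(propan-2-yl)-3,4-dihydro-2H-chromen-6-yl]-3-methylbutan-1-one | CC(C)CC(=O)c1c(OCc3ccccc3)cc2c(c1OCc1ccccc1)C[C@H](C(C)C)C(O)O2
F0 | step 11 | none | none
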